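## Structural features

The target is a cembranolide. A 14-membered carbocycle (ring A, C1–C14 in cembrane numbering, used throughout) is fused across C1–C2 to an α-methylene-γ-butyrolactone (ring B: O, C2, C1, C15, C16(=O), with the exocyclic C17H2 on C15). The ring fusion is trans (1R,2S), and C2 is both the lactone O–CH and allylic to the E-C3=C4 alkene. Ring A holds three E-trisubstituted alkenes (C3=C4, C7=C8, C11=C12), each with its methyl on the carbon remote from an oxygen-bearing allylic CH (C2, C6, C10), so that C2–C13 is a threefold repeat of O–CH–CH=C(Me)–CH2. C6 (S, acetate) and C10 (S, free hydroxyl) are separated from each other and from C1/C2 by E-alkenes, so no centre can direct the next through a small cyclic transition state, and two nearly equivalent allylic carbinols must end up differently acylated. The fragile groups are the α-methylene lactone (Michael acceptor, sensitive to hydride, organometallics and base), the allylic acetate (ionisation, zerovalent palladium, base) and all three allylic C–O bonds (acid-induced transposition). The real difficulty is to close ring A while setting the contiguous C1/C2 pair trans and in the correct absolute sense relative to the distant C6 and C10. The key step exploits two features: the five atoms of ring B (O, C2, C1, C15, C16) are exactly the five atoms of a [2,3]-Wittig transition state, and the alkene next to C2 can be carried as a C3≡C4 alkyne. The alkyne acidifies C2–H and is later converted into the E-methyl alkene under the direction of the C2 hydroxyl that the rearrangement sets free.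

## Logic of the disconnections

33 ⇒ 30 (through 32 and 31). No skeletal bond is cut; the C6 acetate and the C10 hydroxyl are traced back to a TES ether and a TBS ether. The cut is made here because the allylic acetate survives none of the enolate, hydride or organometallic steps, and the two carbinols can only be told apart by the groups they received when each was created. The gain is that only the last three steps handle the acetate and the free C10 hydroxyl. The forward steps must cleave TES in the presence of TBS and of the methylene lactone, and the last desilylation must spare the allylic acetate.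

30 ⇒ 28 ⇒ 26 ⇒ 24. The C15=C17 bond is cut first (C17 returns to formaldehyde), then the acyl C16–O bond together with the C16 oxidation level. Ring B thereby shrinks to a C2 hydroxyl and a vinyl group (C15=C16) on C1. The reason is that the Michael acceptor should appear as late as possible and a vinyl group is a robust two-carbon placeholder for C15–C16. The gain is that the lactone is absent from every step that uses hydride or carbanions. The demands are that hydroboration choose the one monosubstituted alkene over three trisubstituted ones, that the oxidation choose the primary over the allylic secondary alcohol, and that the enolate chemistry at C15 leave C1 untouched.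

24 ⇒ 21 (through 23). The C4–CH3 bond is cut and C3=C4 is returned to a C3≡C4 alkyne. The cut is placed here because the alkyne is what the key step needs, and because its conversion into the E-methyl alkene is directed by the neighbouring C2 hydroxyl. The gain is that one stereodefined trisubstituted alkene is replaced by a geometry-free triple bond. The demand is trans addition with hydride on C3 and aluminium on C4, followed by retention in the iodination and in the methyl coupling.

21 ⇒ 19, the key disconnection. The C1–C2 bond is cut and the O–C16 bond is restored: in one sentence, 21 is the [2,3]-Wittig ring-contraction product of the 17-membered propargylic allylic ether 19. The cut is made here because it removes ring A and both contiguous stereocentres at once and leaves a macrocyclic ether whose only stereochemical information near the future ring fusion is an E-alkene. The demands on the forward step are deprotonation at C2 only, [2,3] in preference to [1,2] shift, the anti relationship at C1/C2, and control of the absolute sense by the base.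

19 ⇒ 18. The C3≡C4 bond is cut by a retro alkyne metathesis to give an acyclic diyne with two methyl caps. Ring closure at a triple bond creates no stereo-element and lies four atoms or more from every stereocentre. The gain is a linear chain. The forward step needs a catalyst that ignores alkenes, ethers and silyl ethers, and high dilution.

18 ⇒ 15 (through 17 and 16). The C5–C6 bond is cut, together with the methyl cap and the TES group, to give an enal and a propargyl unit. This is where C6 is created and tagged. The demand is catalyst-controlled addition to one face of a β,β-disubstituted enal.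

15 ⇒ 10 (through 14, 12 and 11). C6–C7 and C8–CH3 are cut by a retro alkyne carbometalation (C6 returns to formaldehyde), and C9–C10 by the same propargylation as above. One O–CH–CH=C(Me)–CH2 repeat is thereby removed by two operations that are used again elsewhere in the route. The demands are syn methylalumination of the terminal alkyne in the presence of the internal one, and catalyst control at C10.

10 ⇒ 7 ⇒ 3 + 4 (through 9 and 6). C10–C11 and C12–CH3 are cut by the same carbometalation logic, and C13–C14 by alkylation of lithiated 4 with the allylic bromide 3. The gain is a C3 and a C8 building block. The demand is SN2 (not SN2′) attack by the propargylic (not allenylic) terminus.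

3 ⇒ 1 + 2. The O–C16 ether bond is cut. The ether oxygen is the future lactone oxygen, and the E geometry of 1 becomes the trans ring fusion. The demand is mono-substitution of a symmetrical dibromide.

## Other disconnections considered

Alternative 1: the first that comes to mind. The cut is C1–C2 together with the lactone C16–O bond. The forward step is an intramolecular Barbier or Nozaki–Hiyama–Kishi allylation of the seco aldehyde–allylic bromide A1 with CrCl2 (divalent chromium) or Zn, followed by lactonisation to the protected lactone 30. It is several steps shorter. It is not preferred because the end-to-end macrocyclisation and the stereo-determining event are the same step. The cis/trans fusion and the facial sense relative to C6/C10 would be decided by the conformation of a 14-membered chair-like transition state and not by any element that can be chosen. A1 also has to carry an enal and a 2-(bromomethyl)enoate through its synthesis. The chosen plan separates the two tasks: a stereo-neutral ring closure at a triple bond, then a five-membered transition state for C1/C2.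

Alternative 2: the cut is at C11/C12, taken as an alkyne. The forward step is ring-closing alkyne metathesis of the diyne lactone A2 to the cycloalkyne A3, followed by hydroxyl-directed trans-hydrometalation and methylation at C12. It is not preferred because A3 already contains ring B, which does not survive an aluminium hydride, while the ruthenium-catalysed trans-hydrostannation that would tolerate the lactone places tin on C11, the wrong carbon for the methyl group. The lactone would have to be masked, and C1/C2 would still need a separate asymmetric step. In the chosen plan one alkyne does three jobs (ring closure, acidification of C2–H, precursor of C3=C4) and the directing hydroxyl is produced by the key step itself.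

Alternative 3: the cut is C14–C1. The forward step is a radical macrocyclisation of the iodide A4 (Bu3SnH, slow addition) onto C1 of its 3-(bromomethyl)butenolide, with loss of a bromine atom, to give 30 directly and to set C1 trans to C2. It is not preferred on mechanistic grounds. Addition of a primary radical to a β-substituted acceptor is slow compared with hydrogen transfer at the dilution a 14-membered closure needs. The facial choice at C1 would depend on the tether, because the C2 substituent is the tether itself. This acceptor class has no macrocyclic precedent, and C2 would need its own asymmetric step.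

Key step: step 14

Abbreviations: TBS = tert-butyldimethylsilyl, TES = triethylsilyl, TRIP = 3,3′-bis(2,4,6-triisopropylphenyl)-1,1′-binaphthyl-2,2′-diyl hydrogen phosphate, pin = pinacolato.

Assumption: the sense of induction written for (S)-TRIP (steps 6 and 10) is taken by analogy with simple aldehydes. If a first run shows the opposite sense, the antipode of the catalyst is used and nothing else changes. The lithium amide enantiomer in step 14 is the one that a first run shows to give the configuration drawn.

## Route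

Step 1
Reactants: 1 (E)-1,4-dibromobut-2-ene; 2 but-2-yn-1-ol
Product: 3 (E)-1-bromo-4-(but-2-yn-1-yloxy)but-2-ene
Conditions: 2, NaH, THF, 0 °C; added to 1 (3 equiv), 0 °C → rt
Reagents that add atoms: none
Why: Williamson ether synthesis; the excess of symmetrical dibromide favours mono-substitution, and SN2 at the primary allylic carbon keeps the E geometry that later becomes the trans ring fusion.

Step 2
Reactants: 3 (E)-1-bromo-4-(but-2-yn-1-yloxy)but-2-ene; 4 1-(trimethylsilyl)propyne
Product: 6 trimethyl[(5E)-7-(but-2-yn-1-yloxy)hept-5-en-1-yn-1-yl]silane, via 3-lithio-1-(trimethylsilyl)propyne 5 (not isolated)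
Conditions: 4, n-BuLi, TMEDA, Et2O, −5 °C; then 3, −78 → 0 °C
Reagents that add atoms: none
Why: Alkylation of a silyl-capped propargylic anion by an allylic bromide (1,5-enyne synthesis) forms C13–C14; the silyl group steers reaction to the propargylic terminus and the primary allylic bromide reacts by SN2.

Step 3
Reactants: 6 trimethyl[(5E)-7-(but-2-yn-1-yloxy)hept-5-en-1-yn-1-yl]silane
Product: 7 (5E)-7-(but-2-yn-1-yloxy)hept-5-en-1-yne
Conditions: K2CO3, MeOH, rt
Reagents that add atoms: none
Why: Protodesilylation of the alkynylsilane by methoxide; ethers, alkene and internal alkyne are inert.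

Step 4
Reactants: 7 (5E)-7-(but-2-yn-1-yloxy)hept-5-en-1-yne
Product: 9 (2E,6E)-8-(but-2-yn-1-yloxy)-3-methylocta-2,6-dien-1-ol, via alkenyldimethylalane 8 (not isolated)
Conditions: Me3Al (3 equiv), Cp2ZrCl2 (25 mol%), CH2Cl2, 0 °C → rt; then (CH2O)n, 0 °C → rt
Reagents that add atoms: trimethylaluminium C[Al](C)C; formaldehyde (as paraformaldehyde) C=O
Why: Zirconium-catalysed syn-methylalumination (Negishi carboalumination) puts methyl on the internal carbon C12 and aluminium on C11, which fixes the E geometry; the alkenyl–aluminium bond is hydroxymethylated with retention. The terminal alkyne should react far faster than the internal butynyl one.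

Step 5
Reactants: 9 (2E,6E)-8-(but-2-yn-1-yloxy)-3-methylocta-2,6-dien-1-ol
Product: 10 (2E,6E)-8-(but-2-yn-1-yloxy)-3-methylocta-2,6-dienal
Conditions: MnO2, CH2Cl2, rt
Reagents that add atoms: none
Why: Selective oxidation of an allylic alcohol under neutral heterogeneous conditions, which should not isomerise the E-enal.

Step 6
Reactants: 10 (2E,6E)-8-(but-2-yn-1-yloxy)-3-methylocta-2,6-dienal
Product: 11 (4S,5E,9E)-11-(but-2-yn-1-yloxy)-6-methylundeca-5,9-dien-1-yn-4-ol
Conditions: allenylboronic acid pinacol ester (1.5 equiv), (S)-TRIP (5 mol%), 4 Å MS, toluene, 0 °C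
Reagents that add atoms: allenylboronic acid pinacol ester C=C=CB1OC(C)(C)C(C)(C)O1
Why: Chiral phosphoric acid-catalysed propargylation (allenylboration) through a six-membered cyclic transition state gives the homopropargylic alcohol by 1,2-addition; the catalyst, bound to the boronate oxygen and the formyl hydrogen, selects the aldehyde face and sets C10 (S).

Step 7
Reactants: 11 (4S,5E,9E)-11-(but-2-yn-1-yloxy)-6-methylundeca-5,9-dien-1-yn-4-ol
Product: 12 (4S,5E,9E)-11-(but-2-yn-1-yloxy)-4-(TBSO)-6-methylundeca-5,9-dien-1-yne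
Conditions: TBSCl, imidazole, DMF, rt
Reagents that add atoms: tert-butyldimethylsilyl chloride CC(C)(C)[Si](C)(C)Cl
Why: Standard silylation of a secondary alcohol; this tags the C10 oxygen with the group that is removed last.

Step 8
Reactants: 12 (4S,5E,9E)-11-(but-2-yn-1-yloxy)-4-(TBSO)-6-methylundeca-5,9-dien-1-yne
Product: 14 (2E,5S,6E,10E)-12-(but-2-yn-1-yloxy)-5-(TBSO)-3,7-dimethyldodeca-2,6,10-trien-1-ol, via alkenyldimethylalane 13 (not isolated)
Conditions: Me3Al (3 equiv), Cp2ZrCl2 (25 mol%), CH2Cl2, 0 °C → rt; then (CH2O)n, 0 °C → rt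
Reagents that add atoms: trimethylaluminium C[Al](C)C; formaldehyde (as paraformaldehyde) C=O
Why: Second Negishi carboalumination with hydroxymethylation, as in step 4: syn addition sets E-C7=C8 with the methyl on C8 and adds C6; homopropargylic silyl ethers are well tolerated.

Step 9
Reactants: 14 (2E,5S,6E,10E)-12-(but-2-yn-1-yloxy)-5-(TBSO)-3,7-dimethyldodeca-2,6,10-trien-1-ol
Product: 15 (2E,5S,6E,10E)-12-(but-2-yn-1-yloxy)-5-(TBSO)-3,7-dimethyldodeca-2,6,10-trienal
Conditions: MnO2, CH2Cl2, rt
Reagents that add atoms: none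
Why: Allylic alcohol oxidation as in step 5; the silyl ether and the skipped alkenes are untouched.

Step 10
Reactants: 15 (2E,5S,6E,10E)-12-(but-2-yn-1-yloxy)-5-(TBSO)-3,7-dimethyldodeca-2,6,10-trienal
Product: 16 (4S,5E,8S,9E,13E)-15-(but-2-yn-1-yloxy)-8-(TBSO)-6,10-dimethylpentadeca-5,9,13-trien-1-yn-4-ol
Conditions: allenylboronic acid pinacol ester (1.5 equiv), (S)-TRIP (5 mol%), 4 Å MS, toluene, 0 °C
Reagents that add atoms: allenylboronic acid pinacol ester C=C=CB1OC(C)(C)C(C)(C)O1
Why: The same catalyst-controlled propargylation as in step 6 sets C6 (S); the existing C10 centre is four atoms away across an E-alkene, so the catalyst and not the substrate should decide the face.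

Step 11
Reactants: 16 (4S,5E,8S,9E,13E)-15-(but-2-yn-1-yloxy)-8-(TBSO)-6,10-dimethylpentadeca-5,9,13-trien-1-yn-4-ol
Product: 17 (4S,5E,8S,9E,13E)-15-(but-2-yn-1-yloxy)-8-(TBSO)-6,10-dimethyl-4-(TESO)pentadeca-5,9,13-trien-1-yne
Conditions: TESCl, imidazole, CH2Cl2, 0 °C
Reagents that add atoms: chlorotriethylsilane CC[Si](Cl)(CC)CC
Why: Silylation of the C6 hydroxyl with the more labile group, so that it can later be exchanged for acetate while the C10 TBS ether stays.

Step 12
Reactants: 17 (4S,5E,8S,9E,13E)-15-(but-2-yn-1-yloxy)-8-(TBSO)-6,10-dimethyl-4-(TESO)pentadeca-5,9,13-trien-1-yne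
Product: 18 (5S,6E,9S,10E,14E)-16-(but-2-yn-1-yloxy)-9-(TBSO)-7,11-dimethyl-5-(TESO)hexadeca-6,10,14-trien-2-yne
Conditions: n-BuLi, THF, −78 °C; then MeI, −78 °C → rt
Reagents that add atoms: iodomethane CI
Why: Deprotonation of the terminal alkyne (by far the most acidic C–H) and C-methylation supply the methyl cap that alkyne metathesis requires.

Step 13
Reactants: 18 (5S,6E,9S,10E,14E)-16-(but-2-yn-1-yloxy)-9-(TBSO)-7,11-dimethyl-5-(TESO)hexadeca-6,10,14-trien-2-yne
Product: 19 (3E,7E,9S,11E,13S)-9-(TBSO)-7,11-dimethyl-13-(TESO)-1-oxacycloheptadeca-3,7,11-trien-15-yne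
Conditions: Mo(≡CC6H4OMe-4)(OSiPh3)3 (5 mol%), 5 Å MS, toluene (2 mM), rt → 60 °C
Reagents that add atoms: none
Why: Ring-closing alkyne metathesis forms C3≡C4 and the 17-membered ether; uptake of but-2-yne by the sieves drives the equilibrium, the alkylidyne leaves alkenes alone, and no stereo-element is created.

Step 14
Reactants: 19 (3E,7E,9S,11E,13S)-9-(TBSO)-7,11-dimethyl-13-(TESO)-1-oxacycloheptadeca-3,7,11-trien-15-yne
Product: 21 (1R,5S,6E,9S,10E,14R)-9-(TBSO)-14-ethenyl-7,11-dimethyl-5-(TESO)cyclotetradeca-6,10-dien-2-yn-1-ol, via C2-lithiated ether 20 (not isolated)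
Conditions: chiral LiN(CHMePh)2 (the enantiomer that gives 21, from the amine and n-BuLi), THF, −78 → −20 °C; aq. NH4Cl
Reagents that add atoms: none
Why: The amide removes one of the two diastereotopic C2 protons, the most acidic C–H of 19 because the carbanion is flanked by the ether oxygen and the C3≡C4 alkyne (the allylic C16–H and propargylic C5–H bonds each lack one of these two groups), to give 20. 20 rearranges by a concerted suprafacial [2,3]-sigmatropic (Wittig) shift through a five-membered envelope made of C2, O, C16, C15 and C1: the C1–C2 bond forms as the O–C16 bond breaks and the alkene moves to C15=C16. The closest known reaction type is the [2,3]-Wittig ring contraction of macrocyclic propargylic allylic ethers to 2-alkenylcycloalkynols. Ring A is closed by contraction of the preformed 17-membered ether to 14 members, a transannular bond formation and not an end-to-end cyclisation. C1 and C2 should come out anti (the relationship of the trans-fused lactone) because the E-C1=C15 alkene places C14 pseudo-equatorial while the alkynyl group on the carbanion takes the exo position of the envelope. The absolute configuration is set at the deprotonation: the chiral amide selects one C2 proton, the lithiated carbon rearranges faster than it inverts, and C1 follows from C2 through the envelope, with C6 and C10 too remote to override the base. The step needs regioselective metalation and [2,3] in preference to [1,2] shift; the alkyne secures the first, and the low temperature and the allylic migrating terminus secure the second.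

Step 15
Reactants: 21 (1R,5S,6E,9S,10E,14R)-9-(TBSO)-14-ethenyl-7,11-dimethyl-5-(TESO)cyclotetradeca-6,10-dien-2-yn-1-ol
Product: 23 (1R,2Z,5S,6E,9S,10E,14R)-9-(TBSO)-14-ethenyl-3-iodo-7,11-dimethyl-5-(TESO)cyclotetradeca-2,6,10-trien-1-ol, via cyclic alkenylaluminate 22 (not isolated)
Conditions: NaAlH2(OCH2CH2OMe)2, THF, 0 °C → rt; then I2, THF, −78 °C
Reagents that add atoms: iodine II
Why: Hydroxyl-directed trans-hydroalumination of the propargylic alcohol: the C2 alkoxyaluminate delivers hydride to C3 and closes a five-membered ring with aluminium on C4, and iodine cleaves the C4–Al bond with retention, so iodine ends cis to C2. Isolated alkenes and silyl ethers do not react with the hydride.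

Step 16
Reactants: 23 (1R,2Z,5S,6E,9S,10E,14R)-9-(TBSO)-14-ethenyl-3-iodo-7,11-dimethyl-5-(TESO)cyclotetradeca-2,6,10-trien-1-ol
Product: 24 (1R,2E,5S,6E,9S,10E,14R)-9-(TBSO)-14-ethenyl-3,7,11-trimethyl-5-(TESO)cyclotetradeca-2,6,10-trien-1-ol
Conditions: Me2CuLi (from MeLi and CuI, 5 equiv), Et2O, 0 °C
Reagents that add atoms: lithium dimethylcuprate [Li+].C[Cu-]C
Why: Cuprate substitution of a 3-iodoallylic alkoxide proceeds with retention of alkene geometry, so the methyl takes the place cis to C2 and C3=C4 becomes E with the methyl on C4.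

Step 17
Reactants: 24 (1R,2E,5S,6E,9S,10E,14R)-9-(TBSO)-14-ethenyl-3,7,11-trimethyl-5-(TESO)cyclotetradeca-2,6,10-trien-1-ol
Product: 26 (1R,2E,5S,6E,9S,10E,14R)-9-(TBSO)-14-(2-hydroxyethyl)-3,7,11-trimethyl-5-(TESO)cyclotetradeca-2,6,10-trien-1-ol, via bis(9-BBN) adduct 25 (not isolated)
Conditions: 9-BBN-H (2.5 equiv), THF, 0 °C → rt; then NaOH, H2O2, 0 °C
Reagents that add atoms: hydrogen peroxide OO
Why: Anti-Markovnikov hydroboration–oxidation; 9-BBN adds to the monosubstituted vinyl group much faster than to the three trisubstituted ring alkenes and places boron on terminal C16. No stereocentre is touched.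

Step 18
Reactants: 26 (1R,2E,5S,6E,9S,10E,14R)-9-(TBSO)-14-(2-hydroxyethyl)-3,7,11-trimethyl-5-(TESO)cyclotetradeca-2,6,10-trien-1-ol
Product: 28 (3aR,6E,8S,10E,12S,14E,15aR)-8-(TBSO)-6,10,14-trimethyl-12-(TESO)-3a,4,5,8,9,12,13,15a-octahydrocyclotetradeca[b]furan-2(3H)-one, via lactol 27 (not isolated)
Conditions: TEMPO (20 mol%), PhI(OAc)2 (2.5 equiv), CH2Cl2, rt
Reagents that add atoms: none
Why: Oxoammonium-mediated oxidative lactonisation of a 1,4-diol: the primary alcohol is oxidised first, the aldehyde is trapped by the C2 hydroxyl as lactol 27, and this is oxidised to the lactone with the trans fusion already in place.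

Step 19
Reactants: 28 (3aR,6E,8S,10E,12S,14E,15aR)-8-(TBSO)-6,10,14-trimethyl-12-(TESO)-3a,4,5,8,9,12,13,15a-octahydrocyclotetradeca[b]furan-2(3H)-one
Product: 30 (3aR,6E,8S,10E,12S,14E,15aS)-8-(TBSO)-6,10,14-trimethyl-3-methylidene-12-(TESO)-3a,4,5,8,9,12,13,15a-octahydrocyclotetradeca[b]furan-2(3H)-one, via sodium formyl-enolate 29 (not isolated)
Conditions: NaH, HCO2Et, Et2O (cat. EtOH), rt; then (CH2O)n, THF, reflux
Reagents that add atoms: formaldehyde (as paraformaldehyde) C=O
Why: α-Methylenation of a γ-lactone by Claisen formylation at C15, aldol addition of the formyl enolate to formaldehyde, formyl transfer to the new alkoxide and loss of formate; only C15 is enolised, so C1 and C2 keep their configuration.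

Step 20
Reactants: 30 (3aR,6E,8S,10E,12S,14E,15aS)-8-(TBSO)-6,10,14-trimethyl-3-methylidene-12-(TESO)-3a,4,5,8,9,12,13,15a-octahydrocyclotetradeca[b]furan-2(3H)-one
Product: 31 (3aR,6E,8S,10E,12S,14E,15aS)-8-(TBSO)-12-hydroxy-6,10,14-trimethyl-3-methylidene-3a,4,5,8,9,12,13,15a-octahydrocyclotetradeca[b]furan-2(3H)-one
Conditions: PPTS (20 mol%), MeOH/CH2Cl2, 0 °C
Reagents that add atoms: none
Why: Mild acid methanolysis cleaves the secondary TES ether much faster than the secondary TBS ether and is too weak to ionise the allylic C–O bonds or add methanol to the methylene lactone.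

Step 21
Reactants: 31 (3aR,6E,8S,10E,12S,14E,15aS)-8-(TBSO)-12-hydroxy-6,10,14-trimethyl-3-methylidene-3a,4,5,8,9,12,13,15a-octahydrocyclotetradeca[b]furan-2(3H)-one
Product: 32 (3aR,6E,8S,10E,12S,14E,15aS)-8-(TBSO)-6,10,14-trimethyl-3-methylidene-2-oxo-2,3,3a,4,5,8,9,12,13,15a-decahydrocyclotetradeca[b]furan-12-yl acetate
Conditions: Ac2O, pyridine, DMAP (cat.), CH2Cl2, 0 °C → rt
Reagents that add atoms: acetic anhydride CC(=O)OC(C)=O
Why: Acylation of the only free hydroxyl with retention at C6.

Step 22
Reactants: 32 (3aR,6E,8S,10E,12S,14E,15aS)-8-(TBSO)-6,10,14-trimethyl-3-methylidene-2-oxo-2,3,3a,4,5,8,9,12,13,15a-decahydrocyclotetradeca[b]furan-12-yl acetate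
Product: 33 (3aR,6E,8S,10E,12S,14E,15aS)-8-hydroxy-6,10,14-trimethyl-3-methylidene-2-oxo-2,3,3a,4,5,8,9,12,13,15a-decahydrocyclotetradeca[b]furan-12-yl acetate (CNP0168244.1)
Conditions: HF·pyridine, pyridine, THF, 0 °C → rt
Reagents that add atoms: none
Why: Buffered fluoride-mediated desilylation frees the C10 hydroxyl without acyl migration (C6 and C10 are 1,5-related across an E-alkene) and without attack on the Michael acceptor.

## Compound list

1 | (E)-1,4-dibromobut-2-ene | BrC/C=C/CBr | starting material
2 | but-2-yn-1-ol | CC#CCO | starting material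
3 | (E)-1-bromo-4-(but-2-yn-1-yloxy)but-2-ene | CC#CCOC/C=C/CBr | intermediate
4 | 1-(trimethylsilyl)propyne | CC#C[Si](C)(C)C | starting material
5 | 3-lithio-1-(trimethylsilyl)propyne | [Li]CC#C[Si](C)(C)C | intermediate
6 | trimethyl[(5E)-7-(but-2-yn-1-yloxy)hept-5-en-1-yn-1-yl]silane | C[Si](C)(C)C#CCC/C=C/COCC#CC | intermediate
7 | (5E)-7-(but-2-yn-1-yloxy)hept-5-en-1-yne | C#CCC/C=C/COCC#CC | intermediate
8 | [(1E,5E)-7-(but-2-yn-1-yloxy)-2-methylhepta-1,5-dien-1-yl]dimethylalane | C[Al](C)/C=C(\C)CC/C=C/COCC#CC | intermediate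
9 | (2E,6E)-8-(but-2-yn-1-yloxy)-3-methylocta-2,6-dien-1-ol | OC/C=C(\C)CC/C=C/COCC#CC | intermediate
10 | (2E,6E)-8-(but-2-yn-1-yloxy)-3-methylocta-2,6-dienal | O=C/C=C(\C)CC/C=C/COCC#CC | intermediate
11 | (4S,5E,9E)-11-(but-2-yn-1-yloxy)-6-methylundeca-5,9-dien-1-yn-4-ol | C#CC[C@H](O)/C=C(\C)CC/C=C/COCC#CC | intermediate
12 | (4S,5E,9E)-11-(but-2-yn-1-yloxy)-4-(TBSO)-6-methylundeca-5,9-dien-1-yne | C#CC[C@H](O[Si](C)(C)C(C)(C)C)/C=C(\C)CC/C=C/COCC#CC | intermediate
13 | [(1E,4S,5E,9E)-11-(but-2-yn-1-yloxy)-4-(TBSO)-2,6-dimethylundeca-1,5,9-trien-1-yl]dimethylalane | C[Al](C)/C=C(\C)C[C@H](O[Si](C)(C)C(C)(C)C)/C=C(\C)CC/C=C/COCC#CC | intermediate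
14 | (2E,5S,6E,10E)-12-(but-2-yn-1-yloxy)-5-(TBSO)-3,7-dimethyldodeca-2,6,10-trien-1-ol | OC/C=C(\C)C[C@H](O[Si](C)(C)C(C)(C)C)/C=C(\C)CC/C=C/COCC#CC | intermediate
15 | (2E,5S,6E,10E)-12-(but-2-yn-1-yloxy)-5-(TBSO)-3,7-dimethyldodeca-2,6,10-trienal | O=C/C=C(\C)C[C@H](O[Si](C)(C)C(C)(C)C)/C=C(\C)CC/C=C/COCC#CC | intermediate
16 | (4S,5E,8S,9E,13E)-15-(but-2-yn-1-yloxy)-8-(TBSO)-6,10-dimethylpentadeca-5,9,13-trien-1-yn-4-ol | C#CC[C@H](O)/C=C(\C)C[C@H](O[Si](C)(C)C(C)(C)C)/C=C(\C)CC/C=C/COCC#CC | intermediate
17 | (4S,5E,8S,9E,13E)-15-(but-2-yn-1-yloxy)-8-(TBSO)-6,10-dimethyl-4-(TESO)pentadeca-5,9,13-trien-1-yne | C#CC[C@H](O[Si](CC)(CC)CC)/C=C(\C)C[C@H](O[Si](C)(C)C(C)(C)C)/C=C(\C)CC/C=C/COCC#CC | intermediate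
18 | (5S,6E,9S,10E,14E)-16-(but-2-yn-1-yloxy)-9-(TBSO)-7,11-dimethyl-5-(TESO)hexadeca-6,10,14-trien-2-yne | CC#CC[C@H](O[Si](CC)(CC)CC)/C=C(\C)C[C@H](O[Si](C)(C)C(C)(C)C)/C=C(\C)CC/C=C/COCC#CC | intermediate
19 | (3E,7E,9S,11E,13S)-9-(TBSO)-7,11-dimethyl-13-(TESO)-1-oxacycloheptadeca-3,7,11-trien-15-yne | O1CC#CC[C@H](O[Si](CC)(CC)CC)/C=C(\C)C[C@H](O[Si](C)(C)C(C)(C)C)/C=C(\C)CC/C=C/C1 | intermediate
20 | [(3E,7E,9S,11E,13S)-9-(TBSO)-7,11-dimethyl-13-(TESO)-1-oxacycloheptadeca-3,7,11-trien-15-yn-17-yl]lithium (C2-lithiated 19; configuration at the lithiated carbon not defined) | O1C([Li])C#CC[C@H](O[Si](CC)(CC)CC)/C=C(\C)C[C@H](O[Si](C)(C)C(C)(C)C)/C=C(\C)CC/C=C/C1 | intermediate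
21 | (1R,5S,6E,9S,10E,14R)-9-(TBSO)-14-ethenyl-7,11-dimethyl-5-(TESO)cyclotetradeca-6,10-dien-2-yn-1-ol | O[C@H]1C#CC[C@H](O[Si](CC)(CC)CC)/C=C(\C)C[C@H](O[Si](C)(C)C(C)(C)C)/C=C(\C)CC[C@@H]1C=C | intermediate
22 | sodium salt of the cyclic alkenylaluminate of 21 (five-membered O–C2–C3=C4–Al ring, two 2-methoxyethoxy groups on aluminium) | [Na+].COCCO[Al-]1(OCCOC)O[C@H]2/C=C1/C[C@H](O[Si](CC)(CC)CC)/C=C(\C)C[C@H](O[Si](C)(C)C(C)(C)C)/C=C(\C)CC[C@@H]2C=C | intermediate
23 | (1R,2Z,5S,6E,9S,10E,14R)-9-(TBSO)-14-ethenyl-3-iodo-7,11-dimethyl-5-(TESO)cyclotetradeca-2,6,10-trien-1-ol | O[C@H]1/C=C(\I)C[C@H](O[Si](CC)(CC)CC)/C=C(\C)C[C@H](O[Si](C)(C)C(C)(C)C)/C=C(\C)CC[C@@H]1C=C | intermediate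
24 | (1R,2E,5S,6E,9S,10E,14R)-9-(TBSO)-14-ethenyl-3,7,11-trimethyl-5-(TESO)cyclotetradeca-2,6,10-trien-1-ol | O[C@H]1/C=C(\C)C[C@H](O[Si](CC)(CC)CC)/C=C(\C)C[C@H](O[Si](C)(C)C(C)(C)C)/C=C(\C)CC[C@@H]1C=C | intermediate
25 | bis(9-BBN) adduct of 24 (B-alkyl-9-BBN at C16, borinate at the C2 oxygen) | O(B2C3CCCC2CCC3)[C@H]1/C=C(\C)C[C@H](O[Si](CC)(CC)CC)/C=C(\C)C[C@H](O[Si](C)(C)C(C)(C)C)/C=C(\C)CC[C@@H]1CCB2C3CCCC2CCC3 | intermediate
26 | (1R,2E,5S,6E,9S,10E,14R)-9-(TBSO)-14-(2-hydroxyethyl)-3,7,11-trimethyl-5-(TESO)cyclotetradeca-2,6,10-trien-1-ol | O[C@H]1/C=C(\C)C[C@H](O[Si](CC)(CC)CC)/C=C(\C)C[C@H](O[Si](C)(C)C(C)(C)C)/C=C(\C)CC[C@@H]1CCO | intermediate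
27 | lactol of 28 (2-hydroxy in place of 2-oxo; configuration at C16 not defined) | OC1O[C@H]2/C=C(\C)C[C@H](O[Si](CC)(CC)CC)/C=C(\C)C[C@H](O[Si](C)(C)C(C)(C)C)/C=C(\C)CC[C@@H]2C1 | intermediate
28 | (3aR,6E,8S,10E,12S,14E,15aR)-8-(TBSO)-6,10,14-trimethyl-12-(TESO)-3a,4,5,8,9,12,13,15a-octahydrocyclotetradeca[b]furan-2(3H)-one | O=C1O[C@H]2/C=C(\C)C[C@H](O[Si](CC)(CC)CC)/C=C(\C)C[C@H](O[Si](C)(C)C(C)(C)C)/C=C(\C)CC[C@@H]2C1 | intermediate
29 | sodium enolate of the 3-formyl derivative of 28 (enolate geometry not defined) | [Na+].[O-]C=C1C(=O)O[C@H]2/C=C(\C)C[C@H](O[Si](CC)(CC)CC)/C=C(\C)C[C@H](O[Si](C)(C)C(C)(C)C)/C=C(\C)CC[C@H]12 | intermediate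
30 | (3aR,6E,8S,10E,12S,14E,15aS)-8-(TBSO)-6,10,14-trimethyl-3-methylidene-12-(TESO)-3a,4,5,8,9,12,13,15a-octahydrocyclotetradeca[b]furan-2(3H)-one | C=C1C(=O)O[C@H]2/C=C(\C)C[C@H](O[Si](CC)(CC)CC)/C=C(\C)C[C@H](O[Si](C)(C)C(C)(C)C)/C=C(\C)CC[C@H]12 | intermediate
31 | (3aR,6E,8S,10E,12S,14E,15aS)-8-(TBSO)-12-hydroxy-6,10,14-trimethyl-3-methylidene-3a,4,5,8,9,12,13,15a-octahydrocyclotetradeca[b]furan-2(3H)-one | C=C1C(=O)O[C@H]2/C=C(\C)C[C@H](O)/C=C(\C)C[C@H](O[Si](C)(C)C(C)(C)C)/C=C(\C)CC[C@H]12 | intermediate
32 | (3aR,6E,8S,10E,12S,14E,15aS)-8-(TBSO)-6,10,14-trimethyl-3-methylidene-2-oxo-2,3,3a,4,5,8,9,12,13,15a-decahydrocyclotetradeca[b]furan-12-yl acetate | C=C1C(=O)O[C@H]2/C=C(\C)C[C@H](OC(C)=O)/C=C(\C)C[C@H](O[Si](C)(C)C(C)(C)C)/C=C(\C)CC[C@H]12 | intermediate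
33 | (3aR,6E,8S,10E,12S,14E,15aS)-8-hydroxy-6,10,14-trimethyl-3-methylidene-2-oxo-2,3,3a,4,5,8,9,12,13,15a-decahydrocyclotetradeca[b]furan-12-yl acetate (CNP0168244.1) | C=C1C(=O)O[C@H]2/C=C(\C)C[C@H](OC(C)=O)/C=C(\C)C[C@H](O)/C=C(\C)CC[C@H]12 | target

## Step count and risk

Total step count: 22. Longest linear sequence: 22 steps (1 → 33; 2 and 4 enter in steps 1 and 2).

Least certain steps:

Step 14 (key step). The most likely failure is insufficient discrimination by the base between the two C2 protons inside the folded macrocycle, which would give both anti isomers (1R,2R and its inverse relative to fixed C6/C10). Partial [1,2]-shift, or metalation at C16 followed by rearrangement onto the alkyne, could also erode the yield. The fallback reverses the order of rearrangement and ring closure. It sets out from 18: the same lithium amide (as the enantiomer that delivers the 4R,5R alcohol) or n-BuLi effects the acyclic [2,3]-Wittig rearrangement of the (E)-allyl but-2-ynyl ether, where the E → anti rule operates without any ring constraint, to give the acyclic propargylic alcohol (4R,5R,8E,10S,12E,14S)-10-(TBSO)-5-ethenyl-8,12-dimethyl-14-(TESO)octadeca-8,12-dien-2,16-diyn-4-ol F1. Any unwanted anti isomer is removed at this acyclic stage. F1 is capped as its trimethylsilyl ether F2 (TMSCl, imidazole). Ring-closing alkyne metathesis with the molybdenum alkylidyne of step 13 then forms the 14-membered cycloalkyne silyl ether F3 directly, and K2CO3 in MeOH removes the trimethylsilyl group. The fallback comes back to the route at 21.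

Step 8 (and, on a simpler substrate, step 4). The methylalumination may lose chemoselectivity: the internal butynyl alkyne may be carbometalated competitively, the Lewis-acidic aluminium may cleave the allylic propargylic ether, or the TBS group may be lost. The fallback replaces the alkyne carbometalation by a vinylogous aldol and sets out from 10. The silyl dienolate tert-butyl[(1-methoxy-3-methylbuta-1,3-dien-1-yl)oxy]dimethylsilane F4 is made from methyl 3-methylbut-2-enoate with LiN(i-Pr)2 and TBSCl. An enantioselective vinylogous Mukaiyama aldol addition of F4 to 10 (SiCl4, chiral bis-phosphoramide Lewis base, CH2Cl2, −78 °C) should give the γ-adduct methyl (2E,5S,6E,10E)-12-(but-2-yn-1-yloxy)-5-hydroxy-3,7-dimethyldodeca-2,6,10-trienoate F5, with C10 and the E-C7=C8 alkene set together. Silylation gives the TBS ether F6, and i-Bu2AlH reduction of the ester comes back to the route at 14. This bypasses steps 6 to 8.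

Step 15. Hydride delivery from the C2 alkoxyaluminate may be slow or unselective in the 14-membered ring, iodine may add to the vinyl group or to the trisubstituted alkenes, and the TES ether may be lost. The fallback sets out from 21 and replaces hydroalumination by a ruthenium-catalysed trans-hydrosilylation ([Cp*Ru(MeCN)3]PF6, Et3SiH, CH2Cl2). For a propargylic alcohol this places silicon on the distal carbon C4 and gives the vinylsilane (1R,2Z,5S,6E,9S,10E,14R)-9-(TBSO)-14-ethenyl-7,11-dimethyl-3-(triethylsilyl)-5-(TESO)cyclotetradeca-2,6,10-trien-1-ol F7. Iododesilylation with N-iodosuccinimide, with retention, comes back to the route at 23.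

Step 19. Formylation of the hindered lactone enolate may be incomplete, and the alkoxides present may add to the newly formed Michael acceptor. The fallback sets out from 28 and uses a Mannich–elimination sequence. The lithium enolate (LiN(SiMe3)2, THF, −78 °C) is trapped with dimethylmethyleneiminium iodide to give the amine (3aR,6E,8S,10E,12S,14E,15aR)-8-(TBSO)-3-[(dimethylamino)methyl]-6,10,14-trimethyl-12-(TESO)-3a,4,5,8,9,12,13,15a-octahydrocyclotetradeca[b]furan-2(3H)-one F8. Quaternisation with MeI and elimination with NaHCO3 comes back to the route at 30.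

## Further compounds

F1 | step 14 | (4R,5R,8E,10S,12E,14S)-10-(TBSO)-5-ethenyl-8,12-dimethyl-14-(TESO)octadeca-8,12-dien-2,16-diyn-4-ol | O[C@@H](C#CC)[C@@H](C=C)CC/C(C)=C/[C@@H](O[Si](C)(C)C(C)(C)C)C/C(C)=C/[C@@H](O[Si](CC)(CC)CC)CC#CC
F2 | step 14 | trimethylsilyl ether of F1 | C[Si](C)(C)O[C@@H](C#CC)[C@@H](C=C)CC/C(C)=C/[C@@H](O[Si](C)(C)C(C)(C)C)C/C(C)=C/[C@@H](O[Si](CC)(CC)CC)CC#CC
F3 | step 14 | {[(1R,5S,6E,9S,10E,14R)-9-(TBSO)-14-ethenyl-7,11-dimethyl-5-(TESO)cyclotetradeca-6,10-dien-2-yn-1-yl]oxy}trimethylsilane | C[Si](C)(C)O[C@H]1C#CC[C@H](O[Si](CC)(CC)CC)/C=C(\C)C[C@H](O[Si](C)(C)C(C)(C)C)/C=C(\C)CC[C@@H]1C=C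
F4 | step 8 | tert-butyl[(1-methoxy-3-methylbuta-1,3-dien-1-yl)oxy]dimethylsilane | COC(O[Si](C)(C)C(C)(C)C)=CC(C)=C
F5 | step 8 | methyl (2E,5S,6E,10E)-12-(but-2-yn-1-yloxy)-5-hydroxy-3,7-dimethyldodeca-2,6,10-trienoate | COC(=O)/C=C(\C)C[C@H](O)/C=C(\C)CC/C=C/COCC#CC
F6 | step 8 | methyl (2E,5S,6E,10E)-12-(but-2-yn-1-yloxy)-5-(TBSO)-3,7-dimethyldodeca-2,6,10-trienoate | COC(=O)/C=C(\C)C[C@H](O[Si](C)(C)C(C)(C)C)/C=C(\C)CC/C=C/COCC#CC
F7 | step 15 | (1R,2Z,5S,6E,9S,10E,14R)-9-(TBSO)-14-ethenyl-7,11-dimethyl-3-(triethylsilyl)-5-(TESO)cyclotetradeca-2,6,10-trien-1-ol | O[C@H]1/C=C(\[Si](CC)(CC)CC)C[C@H](O[Si](CC)(CC)CC)/C=C(\C)C[C@H](O[Si](C)(C)C(C)(C)C)/C=C(\C)CC[C@@H]1C=C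
F8 | step 19 | (3aR,6E,8S,10E,12S,14E,15aR)-8-(TBSO)-3-[(dimethylamino)methyl]-6,10,14-trimethyl-12-(TESO)-3a,4,5,8,9,12,13,15a-octahydrocyclotetradeca[b]furan-2(3H)-one (both C3 epimers) | CN(C)CC1C(=O)O[C@H]2/C=C(\C)C[C@H](O[Si](CC)(CC)CC)/C=C(\C)C[C@H](O[Si](C)(C)C(C)(C)C)/C=C(\C)CC[C@H]12
A1 | alternative 1 | methyl (2Z,6E,8S,10E,12S,14E)-2-(bromomethyl)-8-(TBSO)-6,10,14-trimethyl-16-oxo-12-(TESO)hexadeca-2,6,10,14-tetraenoate | O=C/C=C(\C)C[C@H](O[Si](CC)(CC)CC)/C=C(\C)C[C@H](O[Si](C)(C)C(C)(C)C)/C=C(\C)CC/C=C(\CBr)C(=O)OC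
A2 | alternative 2 | (4R,5S)-5-[(1E,4S,5E,8S)-8-hydroxy-2,6-dimethyl-4-(TESO)undeca-1,5-dien-9-yn-1-yl]-3-methylidene-4-(pent-3-yn-1-yl)oxolan-2-one | C=C1C(=O)O[C@@H](/C=C(\C)C[C@H](O[Si](CC)(CC)CC)/C=C(\C)C[C@H](O)C#CC)[C@@H]1CCC#CC
A3 | alternative 2 | (3aR,8S,10E,12S,14E,15aS)-8-hydroxy-10,14-dimethyl-3-methylidene-12-(TESO)-6,7-didehydro-3a,4,5,8,9,12,13,15a-octahydrocyclotetradeca[b]furan-2(3H)-one | C=C1C(=O)O[C@H]2/C=C(\C)C[C@H](O[Si](CC)(CC)CC)/C=C(\C)C[C@H](O)C#CCC[C@H]12
A4 | alternative 3 | (5S)-3-(bromomethyl)-5-[(1E,4S,5E,8S,9E)-8-(TBSO)-12-iodo-2,6,10-trimethyl-4-(TESO)dodeca-1,5,9-trien-1-yl]furan-2(5H)-one | O=C1O[C@@H](/C=C(\C)C[C@H](O[Si](CC)(CC)CC)/C=C(\C)C[C@H](O[Si](C)(C)C(C)(C)C)/C=C(\C)CCI)C=C1CBr
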